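**Retrosynthetic overview** (chain carbons: C1 = CH3, C2–C4 = triol carbons, C5 = CH2, C6 = ester carbinol)
1. Target ⇒ acid removal of a C2‑O‑TES ether and a C3/C4 acetonide; ester ⇒ (6R)‑carbinol + 13‑methyltetradecanoic acid.
2. (6R)‑Carbinol ⇒ CBS reduction of the C6 oxazolyl ketone (reagent control; O6 ends syn to O4).
3. Key disconnection C6–C4(oxazole): ketone ⇒ 4‑bromo‑2‑(oxazol‑5‑ylmethyl)oxazole + C1‑metalated 3,4‑O‑isopropylidene‑L‑fucal. The metalated glycal is a cyclic α‑alkoxyvinyl metal, i.e. the acyl anion of 2‑deoxy‑L‑fucose; hydrolysis of the coupled enol ether opens the pyran to the ketone. C2, C3 and C4 come unchanged from L‑fucal.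
4. Bromo‑bis‑oxazole ⇒ C2‑selective Negishi coupling of 2,4‑dibromooxazole with (oxazol‑5‑ylmethyl)zinc chloride.
5. Rings: neither oxazole is built (both are bought). The only ring made is the temporary dioxolane (step 2); the dihydropyran of the glycal is opened in step 3.

Assumption: the acyl chain is read from the SMILES as 13‑methyltetradecanoyl, and compounds 1, 2, 5 and 14 are taken as catalogue compounds (not checked against current supplier listings).

**Step 1**
Reactants: 1 5-(chloromethyl)-1,3-oxazole; 2 2,4-dibromo-1,3-oxazole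
Product: 4 4-bromo-2-(1,3-oxazol-5-ylmethyl)-1,3-oxazole, via oxazol-5-ylmethylzinc chloride 3 (not isolated)
Conditions: Zn dust, LiCl, THF, 25 °C; then 2, Pd(PPh3)4 (3 mol%), THF, 25 °C
Reagents that add atoms: none
Why: LiCl‑promoted zinc insertion into the heterobenzylic C–Cl bond gives a mild organozinc that tolerates the oxazole C2–H, and the Negishi cross‑coupling takes place at C2–Br of 2 (flanked by O and N, it undergoes oxidative addition much faster than C4–Br, as in 2,4‑dihalothiazoles and ‑oxazoles), which leaves C4–Br for step 3; no stereocentre is involved.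

**Step 2**
Reactants: 5 3,4-di-O-acetyl-L-fucal
Product: 7 3,4-O-isopropylidene-L-fucal, via L-fucal 6 (not isolated)
Conditions: K2CO3 (cat.), MeOH, rt; evaporate; Me2C(OMe)2, PPTS (cat.), acetone, rt
Reagents that add atoms: 2,2-dimethoxypropane, COC(C)(C)OC
Why: Zemplén‑type transesterification removes both acetates and mild acid‑catalysed transketalisation closes a dioxolane on the cis‑3,4‑diol without touching the enol ether; the three stereocentres that become C2, C3 and C4 of the target are carried over unchanged from the L‑fuco series.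

**Step 3**
Reactants: 7 3,4-O-isopropylidene-L-fucal; 4 4-bromo-2-(1,3-oxazol-5-ylmethyl)-1,3-oxazole
Product: 11 2-[(4S,5R)-5-[(1S)-1-hydroxyethyl]-2,2-dimethyl-1,3-dioxolan-4-yl]-1-[2-(1,3-oxazol-5-ylmethyl)-1,3-oxazol-4-yl]ethan-1-one, via 1-lithio glycal 8 (not isolated), via glycal zinc chloride 9 (not isolated), via C-aryl glycal 10 (not isolated)
Conditions: t-BuLi, THF, −78 → 0 °C; ZnCl2, 0 °C → rt; 4, Pd2(dba)3/XPhos (cat.), 50 °C; then 0.5 M aq. HCl, THF, 0 °C
Reagents that add atoms: water, O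
Why: α‑Lithiation of the cyclic enol ether at C1 (the vinylic C–H next to the ring oxygen) gives an α‑alkoxyvinyl metal, an acyl‑anion equivalent of 2‑deoxy‑L‑fucose C1, which after Li→Zn exchange undergoes Negishi cross‑coupling with the C4–Br of 4 (the reaction type is known for glycal zinc chlorides and stannanes with aryl halides), so that the future carbonyl carbon C6 is joined to the electrophilic oxazole carbon; Markovnikov hydration of the aryl enol ether in the acidic work‑up then unmasks the ketone, opens the pyran and frees the C2 hydroxyl, with no new stereocentre formed and none of the existing ones touched.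

**Step 4**
Reactants: 11 2-[(4S,5R)-5-[(1S)-1-hydroxyethyl]-2,2-dimethyl-1,3-dioxolan-4-yl]-1-[2-(1,3-oxazol-5-ylmethyl)-1,3-oxazol-4-yl]ethan-1-one
Product: 12 2-[(4S,5S)-2,2-dimethyl-5-[(1S)-1-(triethylsilyloxy)ethyl]-1,3-dioxolan-4-yl]-1-[2-(1,3-oxazol-5-ylmethyl)-1,3-oxazol-4-yl]ethan-1-one
Conditions: TESCl, imidazole, DMAP (cat.), CH2Cl2, 0 °C → rt
Reagents that add atoms: triethylsilyl chloride, CC[Si](Cl)(CC)CC
Why: Silyl ether formation at the only hydroxyl; the δ‑hydroxy aryl ketone equilibrates with its six‑membered lactol under the basic conditions and the secondary alcohol of the open form is the one that is silylated (Curtin–Hammett), which fixes the open‑chain ketone and blocks O2 before O6 is made; no stereocentre is affected (the 5R→5S change is only a CIP priority change caused by silicon).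

**Step 5**
Reactants: 12 2-[(4S,5S)-2,2-dimethyl-5-[(1S)-1-(triethylsilyloxy)ethyl]-1,3-dioxolan-4-yl]-1-[2-(1,3-oxazol-5-ylmethyl)-1,3-oxazol-4-yl]ethan-1-one
Product: 13 (1R)-2-[(4S,5S)-2,2-dimethyl-5-[(1S)-1-(triethylsilyloxy)ethyl]-1,3-dioxolan-4-yl]-1-[2-(1,3-oxazol-5-ylmethyl)-1,3-oxazol-4-yl]ethan-1-ol
Conditions: (S)-Me-CBS (20 mol%), BH3·SMe2, THF, −20 °C; MeOH quench
Reagents that add atoms: none
Why: Corey–Bakshi–Shibata reduction, in which the (S)‑oxazaborolidine delivers hydride to the face that gives the (R)‑carbinol when the planar oxazolyl group is the large and the CH2 chain the small substituent (same sense as acetophenone → (R)‑1‑phenylethanol), so C6 is set by reagent control with O6 syn to O4.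

**Step 6**
Reactants: 13 (1R)-2-[(4S,5S)-2,2-dimethyl-5-[(1S)-1-(triethylsilyloxy)ethyl]-1,3-dioxolan-4-yl]-1-[2-(1,3-oxazol-5-ylmethyl)-1,3-oxazol-4-yl]ethan-1-ol; 14 13-methyltetradecanoic acid
Product: 15 (1R)-2-[(4S,5S)-2,2-dimethyl-5-[(1S)-1-(triethylsilyloxy)ethyl]-1,3-dioxolan-4-yl]-1-[2-(1,3-oxazol-5-ylmethyl)-1,3-oxazol-4-yl]ethyl 13-methyltetradecanoate
Conditions: DCC, DMAP (cat.), CH2Cl2, 0 °C → rt
Reagents that add atoms: none
Why: Steglich esterification of the only free hydroxyl; acylation occurs at oxygen, so C6 keeps its (R) configuration.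

**Step 7**
Reactants: 15 (1R)-2-[(4S,5S)-2,2-dimethyl-5-[(1S)-1-(triethylsilyloxy)ethyl]-1,3-dioxolan-4-yl]-1-[2-(1,3-oxazol-5-ylmethyl)-1,3-oxazol-4-yl]ethyl 13-methyltetradecanoate
Product: 16 (1R,3S,4R,5S)-3,4,5-trihydroxy-1-[2-(1,3-oxazol-5-ylmethyl)-1,3-oxazol-4-yl]hexyl 13-methyltetradecanoate
Conditions: TFA/H2O/THF (1:1:4), 0 °C → rt
Reagents that add atoms: none
Why: Aqueous acid hydrolysis cleaves the TES ether and the isopropylidene ketal in one operation, while the secondary ester is stable to these conditions and is not expected to migrate to O4 at low temperature and short contact time; no stereocentre is touched.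

**Compound list**
1 | 5-(chloromethyl)-1,3-oxazole | ClCc1cnco1 | starting material
2 | 2,4-dibromo-1,3-oxazole | Brc1coc(Br)n1 | starting material
3 | (1,3-oxazol-5-ylmethyl)zinc chloride (formed in situ) | Cl[Zn]Cc1cnco1 | intermediate
4 | 4-bromo-2-(1,3-oxazol-5-ylmethyl)-1,3-oxazole | Brc1coc(Cc2cnco2)n1 | intermediate
5 | 3,4-di-O-acetyl-L-fucal (3,4-di-O-acetyl-1,5-anhydro-2,6-dideoxy-L-lyxo-hex-1-enitol) | C[C@@H]1OC=C[C@H](OC(C)=O)[C@@H]1OC(C)=O | starting material
6 | L-fucal (1,5-anhydro-2,6-dideoxy-L-lyxo-hex-1-enitol; formed in situ) | C[C@@H]1OC=C[C@H](O)[C@@H]1O | intermediate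
7 | 3,4-O-isopropylidene-L-fucal (cis-fused acetonide of 6) | C[C@@H]1OC=C[C@@H]2OC(C)(C)O[C@H]12 | intermediate
8 | 1-lithio-3,4-O-isopropylidene-L-fucal (Li on the enol-ether carbon next to the ring O; formed in situ) | C[C@@H]1OC([Li])=C[C@@H]2OC(C)(C)O[C@H]12 | intermediate
9 | (3,4-O-isopropylidene-L-fucal-1-yl)zinc chloride (formed in situ) | C[C@@H]1OC([Zn]Cl)=C[C@@H]2OC(C)(C)O[C@H]12 | intermediate
10 | 1-C-[2-(1,3-oxazol-5-ylmethyl)-1,3-oxazol-4-yl]-3,4-O-isopropylidene-L-fucal (formed in situ) | C[C@@H]1OC(c3coc(Cc4cnco4)n3)=C[C@@H]2OC(C)(C)O[C@H]12 | intermediate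
11 | 2-[(4S,5R)-5-[(1S)-1-hydroxyethyl]-2,2-dimethyl-1,3-dioxolan-4-yl]-1-[2-(1,3-oxazol-5-ylmethyl)-1,3-oxazol-4-yl]ethan-1-one (open-chain form; equilibrates with its six-membered lactol) | C[C@H](O)[C@H]1OC(C)(C)O[C@H]1CC(=O)c2coc(Cc3cnco3)n2 | intermediate
12 | 2-[(4S,5S)-2,2-dimethyl-5-[(1S)-1-(triethylsilyloxy)ethyl]-1,3-dioxolan-4-yl]-1-[2-(1,3-oxazol-5-ylmethyl)-1,3-oxazol-4-yl]ethan-1-one | C[C@H](O[Si](CC)(CC)CC)[C@H]1OC(C)(C)O[C@H]1CC(=O)c2coc(Cc3cnco3)n2 | intermediate
13 | (1R)-2-[(4S,5S)-2,2-dimethyl-5-[(1S)-1-(triethylsilyloxy)ethyl]-1,3-dioxolan-4-yl]-1-[2-(1,3-oxazol-5-ylmethyl)-1,3-oxazol-4-yl]ethan-1-ol | C[C@H](O[Si](CC)(CC)CC)[C@H]1OC(C)(C)O[C@H]1C[C@@H](O)c2coc(Cc3cnco3)n2 | intermediate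
14 | 13-methyltetradecanoic acid | CC(C)CCCCCCCCCCCC(=O)O | starting material
15 | (1R)-2-[(4S,5S)-2,2-dimethyl-5-[(1S)-1-(triethylsilyloxy)ethyl]-1,3-dioxolan-4-yl]-1-[2-(1,3-oxazol-5-ylmethyl)-1,3-oxazol-4-yl]ethyl 13-methyltetradecanoate | C[C@H](O[Si](CC)(CC)CC)[C@H]1OC(C)(C)O[C@H]1C[C@@H](OC(=O)CCCCCCCCCCCC(C)C)c2coc(Cc3cnco3)n2 | intermediate
16 | (1R,3S,4R,5S)-3,4,5-trihydroxy-1-[2-(1,3-oxazol-5-ylmethyl)-1,3-oxazol-4-yl]hexyl 13-methyltetradecanoate | CC(C)CCCCCCCCCCCC(=O)O[C@H](C[C@H](O)[C@H](O)[C@H](C)O)c1coc(Cc2cnco2)n1 | target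

**Totals**
Total step count: 7. Longest linear sequence: 6 steps (5 → 7 → 11 → 12 → 13 → 15 → 16); step 1 is the only side branch.

**Steps most likely to fail, with fallbacks**

Step 3 (metalation, cross‑coupling and unmasking in one pot). The risks are incomplete C1‑lithiation of the acetonide‑protected glycal, slow oxidative addition into the C4–Br bond, and interference of lithium/zinc salts or residual base with the bromide partner. The fallback leaves the route at 7 and rejoins it at 10, which is then hydrolysed to 11 by the same acid treatment. The acyl‑anion equivalent is isolated as a tin reagent instead of being used as the zinc species. Lithiation of 7 and quench with Bu3SnCl gives 1-(tributylstannyl)-3,4-O-isopropylidene-L-fucal F1, which is purified on Et3N‑deactivated silica. Copper‑assisted Stille coupling of F1 with 4 (Pd(PPh3)4, CuI, DMF, 50 °C) gives 10. This separates the strongly basic metalation from the palladium step.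

Step 4 (trapping the open‑chain hydroxy ketone). If 11 sits mainly as the lactol, silylation may go to the anomeric oxygen. The fallback leaves at 11 and rejoins at the target 16, with no protecting group on O2. Asymmetric transfer hydrogenation of 11 (RuCl[(R,R)-TsDPEN](p-cymene), HCO2H/Et3N; free hydroxyl tolerated, the open‑chain ketone is drained from the equilibrium) gives the diol (1R)-2-[(4S,5R)-5-[(1S)-1-hydroxyethyl]-2,2-dimethyl-1,3-dioxolan-4-yl]-1-[2-(1,3-oxazol-5-ylmethyl)-1,3-oxazol-4-yl]ethan-1-ol F2. Site‑selective Steglich acylation with 14 at −20 °C takes the unhindered heterobenzylic hydroxyl (the other one is flanked by the methyl group and the dioxolane) and gives the mono‑ester (1R)-2-[(4S,5R)-5-[(1S)-1-hydroxyethyl]-2,2-dimethyl-1,3-dioxolan-4-yl]-1-[2-(1,3-oxazol-5-ylmethyl)-1,3-oxazol-4-yl]ethyl 13-methyltetradecanoate F3. Acid hydrolysis of the acetonide as in step 7 then gives 16.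

Step 5 (C6 stereocentre). The oxazole nitrogen next to the carbonyl and the β‑oxygenated chain may erode or mismatch the CBS selectivity. The fallback leaves at 12 and rejoins at 15, replacing reagent control by a stereoconvergent sequence. Reduction of 12 with NaBH4 (MeOH, −40 °C) gives 13 together with its C6 epimer (1S)-2-[(4S,5S)-2,2-dimethyl-5-[(1S)-1-(triethylsilyloxy)ethyl]-1,3-dioxolan-4-yl]-1-[2-(1,3-oxazol-5-ylmethyl)-1,3-oxazol-4-yl]ethan-1-ol F4, and the two are separated. Compound 13 continues through step 6. F4 is esterified with inversion by Mitsunobu reaction with 14 (PPh3, DIAD, toluene, 0 °C) to the same ester 15, so both epimers converge.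

**Further compounds**
F1 | step 3 | 1-(tributylstannyl)-3,4-O-isopropylidene-L-fucal | C[C@@H]1OC([Sn](CCCC)(CCCC)CCCC)=C[C@@H]2OC(C)(C)O[C@H]12
F2 | step 4 | (1R)-2-[(4S,5R)-5-[(1S)-1-hydroxyethyl]-2,2-dimethyl-1,3-dioxolan-4-yl]-1-[2-(1,3-oxazol-5-ylmethyl)-1,3-oxazol-4-yl]ethan-1-ol | C[C@H](O)[C@H]1OC(C)(C)O[C@H]1C[C@@H](O)c2coc(Cc3cnco3)n2
F3 | step 4 | (1R)-2-[(4S,5R)-5-[(1S)-1-hydroxyethyl]-2,2-dimethyl-1,3-dioxolan-4-yl]-1-[2-(1,3-oxazol-5-ylmethyl)-1,3-oxazol-4-yl]ethyl 13-methyltetradecanoate | C[C@H](O)[C@H]1OC(C)(C)O[C@H]1C[C@@H](OC(=O)CCCCCCCCCCCC(C)C)c2coc(Cc3cnco3)n2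
F4 | step 5 | (1S)-2-[(4S,5S)-2,2-dimethyl-5-[(1S)-1-(triethylsilyloxy)ethyl]-1,3-dioxolan-4-yl]-1-[2-(1,3-oxazol-5-ylmethyl)-1,3-oxazol-4-yl]ethan-1-ol | C[C@H](O[Si](CC)(CC)CC)[C@H]1OC(C)(C)O[C@H]1C[C@H](O)c2coc(Cc3cnco3)n2
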